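**Retrosynthetic overview**

- The target is reached by one BCl3 cleavage of three benzyl ethers and the peri (5-O) methyl ether of a fully O-protected biflavanone; no stereocentre is touched.
- Both pyranone rings and both C3 centres come from one radical chain operation on an acyclic 1,4-diaryl-1,4-bis(aryloxy)but-2-yne that carries an aryl selenoester at one end and an aryl aldehyde at the other. The pyranone ring of unit M closes first (aroyl radical onto the alkyne), the formyl hydrogen is handed to the vinyl radical, and the pyranone ring of unit H closes second (aroyl radical onto the new enone).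
- The two C2 centres come from two Mitsunobu etherifications (inversion) of propargylic alcohols made by two catalyst-controlled alkynylations of aromatic aldehydes.
- The four benzene rings are bought; an acetylene linchpin supplies the C3–C3 bond of the dimer.

Naming: unit M is the flavanone half with the 7- and 4'-methoxy groups, unit H is the half with free 7- and 4'-hydroxyls; C2, C3 and C4 refer to the pyranone ring of the unit named.

Assumption: (R,R)-ProPhenol with ZnMe2 gives the (S)-configured propargylic alcohols needed in steps 2 and 5; if the sense of induction is the reverse, (S,S)-ProPhenol is used in both steps with no other change.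

**Step 1**
Reactants: 1 2,4,6-trihydroxybenzaldehyde
Product: 2 4,6-bis(benzyloxy)-2-hydroxybenzaldehyde
Conditions: BnBr (2.1 equiv), K2CO3 (2.2 equiv), DMF, 0 °C to rt
Reagents that add atoms: benzyl bromide, BrCc1ccccc1
Why: Williamson etherification in which the 4-OH and one of the two equivalent ortho-OH groups are benzylated while the last ortho-OH stays free because it is held in a hydrogen bond to the formyl group.

**Step 2**
Reactants: 3 4-(benzyloxy)benzaldehyde; 4 ethynyltrimethylsilane
Product: 6 (1S)-1-[4-(benzyloxy)phenyl]-3-(trimethylsilyl)prop-2-yn-1-ol, via methylzinc acetylide 5 (not isolated)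
Conditions: ZnMe2 (3 equiv), (R,R)-ProPhenol (10 mol%), Ph3P=O (20 mol%), PhMe, 0 °C; aq. NH4Cl
Reagents that add atoms: none
Why: Trost zinc–ProPhenol asymmetric alkynylation of an aldehyde, in which the dinuclear zinc catalyst delivers the alkynyl group to one face of the aldehyde and sets the (S) carbinol centre.

**Step 3**
Reactants: 6 (1S)-1-[4-(benzyloxy)phenyl]-3-(trimethylsilyl)prop-2-yn-1-ol; 2 4,6-bis(benzyloxy)-2-hydroxybenzaldehyde
Product: 7 4,6-bis(benzyloxy)-2-{[(1R)-1-[4-(benzyloxy)phenyl]-3-(trimethylsilyl)prop-2-yn-1-yl]oxy}benzaldehyde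
Conditions: PPh3, DIAD, PhMe, −20 °C to rt
Reagents that add atoms: none
Why: Mitsunobu etherification with the acidic ortho-formyl phenol, in which SN2 displacement at the propargylic carbinol inverts (S) to the (R) aryl ether centre that becomes C2 of unit H.

**Step 4**
Reactants: 7 4,6-bis(benzyloxy)-2-{[(1R)-1-[4-(benzyloxy)phenyl]-3-(trimethylsilyl)prop-2-yn-1-yl]oxy}benzaldehyde
Product: 8 4,6-bis(benzyloxy)-2-{[(1S)-1-[4-(benzyloxy)phenyl]prop-2-yn-1-yl]oxy}benzaldehyde
Conditions: K2CO3 (0.2 equiv), MeOH/THF, 0 °C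
Reagents that add atoms: none
Why: Base-catalysed protodesilylation of the alkynylsilane, which leaves the ether centre untouched (the descriptor changes from R to S only because ethynyl ranks below aryl).

**Step 5**
Reactants: 8 4,6-bis(benzyloxy)-2-{[(1S)-1-[4-(benzyloxy)phenyl]prop-2-yn-1-yl]oxy}benzaldehyde; 9 4-methoxybenzaldehyde
Product: 11 4,6-bis(benzyloxy)-2-{[(1R,4S)-1-[4-(benzyloxy)phenyl]-4-hydroxy-4-(4-methoxyphenyl)but-2-yn-1-yl]oxy}benzaldehyde, via methylzinc acetylide 10 (not isolated)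
Conditions: 9 (3 equiv), ZnMe2 (3 equiv), (R,R)-ProPhenol (20 mol%), Ph3P=O (40 mol%), PhMe, 0 °C; aq. NH4Cl
Reagents that add atoms: none
Why: Second Trost zinc–ProPhenol alkynylation, catalyst-controlled because the existing centre lies across the linear alkyne, in which the unhindered 4-methoxybenzaldehyde in excess reacts in preference to the doubly ortho-substituted, strongly deactivated formyl group of 8 and the new carbinol centre is set (S).

**Step 6**
Reactants: 12 2-hydroxy-4,6-dimethoxybenzoic acid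
Product: 13 Se-phenyl 2-hydroxy-4,6-dimethoxybenzenecarboselenoate
Conditions: PhSeSePh (1.1 equiv), PBu3 (1.2 equiv), CH2Cl2, rt
Reagents that add atoms: diphenyl diselenide, c1ccc(cc1)[Se][Se]c1ccccc1
Why: Phosphine–diselenide redox condensation of a carboxylic acid to a selenoester, in which phenylselenolate attacks the phosphorus-activated acyl group and the chelated phenol is left free; no stereocentre is involved.

**Step 7**
Reactants: 11 4,6-bis(benzyloxy)-2-{[(1R,4S)-1-[4-(benzyloxy)phenyl]-4-hydroxy-4-(4-methoxyphenyl)but-2-yn-1-yl]oxy}benzaldehyde; 13 Se-phenyl 2-hydroxy-4,6-dimethoxybenzenecarboselenoate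
Product: 14 Se-phenyl 2-{[(1R,4R)-4-[3,5-bis(benzyloxy)-2-formylphenoxy]-4-[4-(benzyloxy)phenyl]-1-(4-methoxyphenyl)but-2-yn-1-yl]oxy}-4,6-dimethoxybenzenecarboselenoate
Conditions: PPh3, DIAD, PhMe, −20 °C to rt
Reagents that add atoms: none
Why: Second Mitsunobu etherification, in which SN2 inversion turns the (S) carbinol into the (R) aryl ether centre that becomes C2 of unit M, and any stereochemical leakage appears as a diastereomer of 14 that chromatography removes.

**Step 8**
Reactants: 14 Se-phenyl 2-{[(1R,4R)-4-[3,5-bis(benzyloxy)-2-formylphenoxy]-4-[4-(benzyloxy)phenyl]-1-(4-methoxyphenyl)but-2-yn-1-yl]oxy}-4,6-dimethoxybenzenecarboselenoate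
Product: 19 (2S,3S)-3-[(2S,3R)-5,7-bis(benzyloxy)-2-[4-(benzyloxy)phenyl]-4-oxochroman-3-yl]-5,7-dimethoxy-2-(4-methoxyphenyl)chroman-4-one, via first aroyl radical 15 (not isolated), via vinyl radical 16 (not isolated), via second aroyl radical 17 (not isolated), via alpha-keto radical 18 (not isolated)
Conditions: (Me3Si)3SiH (1.3 equiv) + AIBN (0.3 equiv) by syringe pump over 10 h, PhH (2 mM in 14), 80 °C
Reagents that add atoms: none
Why: Proposed new method: a radical-translocation double cyclisation in which the silyl radical takes PhSe from the selenoester to give aroyl radical 15, which closes the pyranone ring of unit M by 6-exo-dig attack on the alkyne; vinyl radical 16 then takes the formyl hydrogen of the other arene by 1,6-hydrogen transfer; the new aroyl radical 17 adds 6-exo-trig to the enone carbon that has just received that hydrogen, under allylic 1,3-strain control (ether C–H in the alkene plane, aryl group opposite the incoming acyl carbon, whichever enone geometry is present), so that C3 of unit H is set trans to C2 (3R beside 2S); alpha-keto radical 18 finally takes hydrogen from the bulky silane on the face anti to the pseudo-axial 4-methoxyphenyl group (Giese anti rule), so that C3 of unit M is set cis to C2 (3S beside 2S) under neutral conditions that cannot epimerise it; the order of ring closure, and with it which unit becomes cis, is fixed because only the selenoester can start the chain; the closest known reactions are acyl radical cyclisations of aryl selenoesters, formyl hydrogen translocation to vinyl radicals, and intramolecular Giese acylation of enones.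

**Step 9**
Reactants: 19 (2S,3S)-3-[(2S,3R)-5,7-bis(benzyloxy)-2-[4-(benzyloxy)phenyl]-4-oxochroman-3-yl]-5,7-dimethoxy-2-(4-methoxyphenyl)chroman-4-one
Product: 20 (2S,3S)-3-[(2S,3R)-5,7-dihydroxy-2-(4-hydroxyphenyl)-4-oxochroman-3-yl]-5-hydroxy-7-methoxy-2-(4-methoxyphenyl)chroman-4-one
Conditions: BCl3 (10 equiv), C6HMe5 (10 equiv), CH2Cl2, −78 °C then 0 °C; MeOH/H2O
Reagents that add atoms: none
Why: Lewis acid ether cleavage in which BCl3 removes the three benzyl groups (benzyl cation trapped by pentamethylbenzene) and, through its chelate with the C4 carbonyl, only the peri 5-methoxy group of unit M, while the 7- and 4'-methoxy groups survive and the cold, non-basic medium breaks no bond to a stereocentre and does not enolise the cis ring.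

**Compound list**

1 | 2,4,6-trihydroxybenzaldehyde | O=Cc1c(O)cc(O)cc1O | starting material
2 | 4,6-bis(benzyloxy)-2-hydroxybenzaldehyde | O=Cc1c(O)cc(OCc2ccccc2)cc1OCc1ccccc1 | intermediate
3 | 4-(benzyloxy)benzaldehyde | O=Cc1ccc(OCc2ccccc2)cc1 | starting material
4 | ethynyltrimethylsilane | C#C[Si](C)(C)C | starting material
5 | methyl[(trimethylsilyl)ethynyl]zinc | C[Zn]C#C[Si](C)(C)C | intermediate
6 | (1S)-1-[4-(benzyloxy)phenyl]-3-(trimethylsilyl)prop-2-yn-1-ol | C[Si](C)(C)C#C[C@@H](O)c1ccc(OCc2ccccc2)cc1 | intermediate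
7 | 4,6-bis(benzyloxy)-2-{[(1R)-1-[4-(benzyloxy)phenyl]-3-(trimethylsilyl)prop-2-yn-1-yl]oxy}benzaldehyde | C[Si](C)(C)C#C[C@H](Oc1cc(OCc2ccccc2)cc(OCc2ccccc2)c1C=O)c1ccc(OCc2ccccc2)cc1 | intermediate
8 | 4,6-bis(benzyloxy)-2-{[(1S)-1-[4-(benzyloxy)phenyl]prop-2-yn-1-yl]oxy}benzaldehyde (same geometry as 7) | C#C[C@H](Oc1cc(OCc2ccccc2)cc(OCc2ccccc2)c1C=O)c1ccc(OCc2ccccc2)cc1 | intermediate
9 | 4-methoxybenzaldehyde | COc1ccc(C=O)cc1 | starting material
10 | {(3R)-3-[3,5-bis(benzyloxy)-2-formylphenoxy]-3-[4-(benzyloxy)phenyl]prop-1-yn-1-yl}(methyl)zinc (same geometry as 8) | C[Zn]C#C[C@H](Oc1cc(OCc2ccccc2)cc(OCc2ccccc2)c1C=O)c1ccc(OCc2ccccc2)cc1 | intermediate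
11 | 4,6-bis(benzyloxy)-2-{[(1R,4S)-1-[4-(benzyloxy)phenyl]-4-hydroxy-4-(4-methoxyphenyl)but-2-yn-1-yl]oxy}benzaldehyde | COc1ccc([C@H](O)C#C[C@H](Oc2cc(OCc3ccccc3)cc(OCc3ccccc3)c2C=O)c2ccc(OCc3ccccc3)cc2)cc1 | intermediate
12 | 2-hydroxy-4,6-dimethoxybenzoic acid | COc1cc(O)c(C(=O)O)c(OC)c1 | starting material
13 | Se-phenyl 2-hydroxy-4,6-dimethoxybenzenecarboselenoate | COc1cc(O)c(C(=O)[Se]c2ccccc2)c(OC)c1 | intermediate
14 | Se-phenyl 2-{[(1R,4R)-4-[3,5-bis(benzyloxy)-2-formylphenoxy]-4-[4-(benzyloxy)phenyl]-1-(4-methoxyphenyl)but-2-yn-1-yl]oxy}-4,6-dimethoxybenzenecarboselenoate | COc1ccc([C@@H](Oc2cc(OC)cc(OC)c2C(=O)[Se]c2ccccc2)C#C[C@H](Oc2cc(OCc3ccccc3)cc(OCc3ccccc3)c2C=O)c2ccc(OCc3ccccc3)cc2)cc1 | intermediate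
15 | first aroyl radical: 14 with the C(=O)SePh group turned into a C(=O) radical, both ether centres as in 14 | COc1ccc([C@@H](Oc2cc(OC)cc(OC)c2[C]=O)C#C[C@H](Oc2cc(OCc3ccccc3)cc(OCc3ccccc3)c2C=O)c2ccc(OCc3ccccc3)cc2)cc1 | intermediate
16 | vinyl radical: pyranone ring of unit M closed, radical on the exocyclic alkylidene carbon, formyl group still present, both stereocentres with the geometry of 14 | COc1ccc([C@H]2Oc3cc(OC)cc(OC)c3C(=O)C2=[C][C@H](Oc2cc(OCc3ccccc3)cc(OCc3ccccc3)c2C=O)c2ccc(OCc3ccccc3)cc2)cc1 | intermediate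
17 | second aroyl radical: 3-alkylidene flavanone of unit M (E/Z not fixed) with the formyl group of the other arene turned into a C(=O) radical, both stereocentres with the geometry of 14 | COc1ccc([C@H]2Oc3cc(OC)cc(OC)c3C(=O)C2=C[C@H](Oc2cc(OCc3ccccc3)cc(OCc3ccccc3)c2[C]=O)c2ccc(OCc3ccccc3)cc2)cc1 | intermediate
18 | alpha-keto radical: both pyranone rings closed, radical at C3 of unit M, (2S) in unit M and (2S,3R) in unit H | COc1ccc([C@H]2Oc3cc(OC)cc(OC)c3C(=O)[C]2[C@H]2C(=O)c3c(OCc4ccccc4)cc(OCc4ccccc4)cc3O[C@@H]2c2ccc(OCc3ccccc3)cc2)cc1 | intermediate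
19 | (2S,3S)-3-[(2S,3R)-5,7-bis(benzyloxy)-2-[4-(benzyloxy)phenyl]-4-oxochroman-3-yl]-5,7-dimethoxy-2-(4-methoxyphenyl)chroman-4-one | COc1ccc([C@H]2Oc3cc(OC)cc(OC)c3C(=O)[C@H]2[C@H]2C(=O)c3c(OCc4ccccc4)cc(OCc4ccccc4)cc3O[C@@H]2c2ccc(OCc3ccccc3)cc2)cc1 | intermediate
20 | (2S,3S)-3-[(2S,3R)-5,7-dihydroxy-2-(4-hydroxyphenyl)-4-oxochroman-3-yl]-5-hydroxy-7-methoxy-2-(4-methoxyphenyl)chroman-4-one (CNP0279849.1) | COc1ccc([C@H]2Oc3cc(OC)cc(O)c3C(=O)[C@H]2[C@H]2C(=O)c3c(O)cc(O)cc3O[C@@H]2c2ccc(O)cc2)cc1 | target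

**Totals**

Total step count: 9.
Longest linear sequence: 7 steps (3 → 6 → 7 → 8 → 11 → 14 → 19 → 20); steps 1 and 6 are side branches.

**Steps most likely to fail, with fallbacks**

Step 8 (radical cascade). The vinyl radical may be reduced by the silane before it takes the formyl hydrogen, or it may add to the formyl carbonyl or to the neighbouring arene instead. The fallback sets out from 14 and comes back at 19, and closes the rings in two operations in the same order. Reduction of 14 with Bu3SnH at high concentration (0.3 M, AIBN, PhH, 80 °C) stops after the first ring closure and gives 4,6-bis(benzyloxy)-2-{[(1S)-1-[4-(benzyloxy)phenyl]-2-[(2R)-5,7-dimethoxy-2-(4-methoxyphenyl)-4-oxochroman-3-ylidene]ethyl]oxy}benzaldehyde F1 as an E/Z mixture. A thiol-catalysed radical-chain hydroacylation (tert-dodecanethiol 10 mol%, di-tert-butyl hyponitrite, dioxane, 60 °C) then closes the second ring. The thiyl radical takes the formyl hydrogen, the aroyl radical adds to the enone as in step 8, and the thiol hands hydrogen to the alpha-keto radical anti to the 4-methoxyphenyl group, which gives 19.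

Step 7 (Mitsunobu at the 4-methoxyphenyl carbinol). This alcohol ionises easily, so part of the material may react through the cation and lose configuration, and the hindered phenol 13 may be slow. The fallback sets out from 9, uses 13, 3 and 2 as partners, and comes back at 14; it makes the 4-methoxyphenyl ether centre by catalyst control instead of inversion.
- HC≡CMgBr adds to 9 (THF, 0 °C) to give racemic 1-(4-methoxyphenyl)prop-2-yn-1-ol F2.
- Boc2O with DMAP gives racemic tert-butyl 1-(4-methoxyphenyl)prop-2-yn-1-yl carbonate F3.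
- A copper allenylidene propargylic etherification of F3 with phenol 13 ((CuOTf)2·C6H6 5 mol%, chiral Ph-pybox, iPr2NEt, −20 °C) gives Se-phenyl 2-{[(1S)-1-(4-methoxyphenyl)prop-2-yn-1-yl]oxy}-4,6-dimethoxybenzenecarboselenoate F4 from the racemate.
- ZnMe2/(R,R)-ProPhenol alkynylation of aldehyde 3 with F4 gives Se-phenyl 2-{[(1R,4S)-4-[4-(benzyloxy)phenyl]-4-hydroxy-1-(4-methoxyphenyl)but-2-yn-1-yl]oxy}-4,6-dimethoxybenzenecarboselenoate F5.
- Mitsunobu reaction of F5 with phenol 2 (the coupling type of step 3) gives 14.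

Step 5 (alkynylation in the presence of the formyl group of 8). The zinc acetylide or ZnMe2 may attack the formyl group of 8, or the reaction with the deactivated 4-methoxybenzaldehyde may be slow and poorly selective. The fallback sets out from 8 and comes back at 11 by masking the formyl group. MeOH with PPTS and 3 Å molecular sieves gives 1,5-bis(benzyloxy)-3-{[(1S)-1-[4-(benzyloxy)phenyl]prop-2-yn-1-yl]oxy}-2-(dimethoxymethyl)benzene F6. The ZnMe2/(R,R)-ProPhenol alkynylation of 9 with F6 gives (1S,4R)-4-[3,5-bis(benzyloxy)-2-(dimethoxymethyl)phenoxy]-4-[4-(benzyloxy)phenyl]-1-(4-methoxyphenyl)but-2-yn-1-ol F7. PPTS in wet acetone returns 11.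

**Further compounds**

F1 | step 8 | 4,6-bis(benzyloxy)-2-{[(1S)-1-[4-(benzyloxy)phenyl]-2-[(2R)-5,7-dimethoxy-2-(4-methoxyphenyl)-4-oxochroman-3-ylidene]ethyl]oxy}benzaldehyde (E/Z mixture) | COc1ccc([C@H]2Oc3cc(OC)cc(OC)c3C(=O)C2=C[C@H](Oc2cc(OCc3ccccc3)cc(OCc3ccccc3)c2C=O)c2ccc(OCc3ccccc3)cc2)cc1
F2 | step 7 | rac-1-(4-methoxyphenyl)prop-2-yn-1-ol | COc1ccc(C(O)C#C)cc1
F3 | step 7 | rac-tert-butyl 1-(4-methoxyphenyl)prop-2-yn-1-yl carbonate | CC(C)(C)OC(=O)OC(C#C)c1ccc(OC)cc1
F4 | step 7 | Se-phenyl 2-{[(1S)-1-(4-methoxyphenyl)prop-2-yn-1-yl]oxy}-4,6-dimethoxybenzenecarboselenoate | COc1ccc([C@@H](Oc2cc(OC)cc(OC)c2C(=O)[Se]c2ccccc2)C#C)cc1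
F5 | step 7 | Se-phenyl 2-{[(1R,4S)-4-[4-(benzyloxy)phenyl]-4-hydroxy-1-(4-methoxyphenyl)but-2-yn-1-yl]oxy}-4,6-dimethoxybenzenecarboselenoate | COc1ccc([C@@H](Oc2cc(OC)cc(OC)c2C(=O)[Se]c2ccccc2)C#C[C@@H](O)c2ccc(OCc3ccccc3)cc2)cc1
F6 | step 5 | 1,5-bis(benzyloxy)-3-{[(1S)-1-[4-(benzyloxy)phenyl]prop-2-yn-1-yl]oxy}-2-(dimethoxymethyl)benzene | C#C[C@H](Oc1cc(OCc2ccccc2)cc(OCc2ccccc2)c1C(OC)OC)c1ccc(OCc2ccccc2)cc1
F7 | step 5 | (1S,4R)-4-[3,5-bis(benzyloxy)-2-(dimethoxymethyl)phenoxy]-4-[4-(benzyloxy)phenyl]-1-(4-methoxyphenyl)but-2-yn-1-ol | COc1ccc([C@H](O)C#C[C@H](Oc2cc(OCc3ccccc3)cc(OCc3ccccc3)c2C(OC)OC)c2ccc(OCc3ccccc3)cc2)cc1
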